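The cyclohexadienone ring is closed last, between the ring carbonyl carbon that lies between the C-methyl and C-benzoyl carbons and the benzoyl-bearing carbon. The feature exploited is the diprenylated quaternary ring carbon: it cannot enolise, so an open chain carrying it can only cyclise by C-acylation of the 1-phenyl-1,3-diketone carbon. The acyl donor is stored in a temporary 1,3-dioxin-4-one ring, which also steers both prenylations to the one activated methylene. On heating, this ring loses acetone and the acylketene released is captured by the diketone carbon, giving the enolised trione in one operation. The precursor is a 5-methyldioxinone bearing the 1,1-diprenyl-2,4-dioxo-4-phenylbutyl chain at C6.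

Key step: step 4

Assumption: dioxinone 1 is taken as a purchasable building block; 8 and 10 are drawn as single tautomers of equilibrating enol systems, and the target is achiral (two identical prenyl groups on the quaternary carbon).

Step 1
Reactants: 1 2,2,5,6-tetramethyl-4H-1,3-dioxin-4-one; 2 acetyl chloride
Product: 3 2,2,5-trimethyl-6-(2-oxopropyl)-4H-1,3-dioxin-4-one
Conditions: 1 (2 equiv), LiN(SiMe3)2 (2 equiv), THF, −78 °C; then 2 (1 equiv), −78 °C; 1 M HCl work-up
Reagents that add atoms: none
Why: Deprotonation of the 6-methyl group gives the lithium dienolate, which is acylated at its γ-carbon by acetyl chloride, while the second equivalent of dienolate takes up the acidic proton of the product and so prevents a second acylation (vinylogous Claisen-type γ-acylation of a dioxinone dienolate).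

Step 2
Reactants: 3 2,2,5-trimethyl-6-(2-oxopropyl)-4H-1,3-dioxin-4-one; 4 1-bromo-3-methylbut-2-ene (prenyl bromide)
Product: 6 6-[6-methyl-3-(3-methylbut-2-en-1-yl)-2-oxohept-5-en-3-yl]-2,2,5-trimethyl-4H-1,3-dioxin-4-one, via monoprenyl keto-dioxinone 5 (not isolated)
Conditions: 4 (2.5 equiv), Cs2CO3 (3 equiv), MeCN, 0 → 40 °C
Reagents that add atoms: none
Why: The CH2 between the ketone and C6 of the dioxinone is the only doubly activated position, so two successive SN2 C-alkylations of its enolate should build the quaternary carbon, while the dioxinone ring keeps the future C-methyl carbon sp2 and unreactive (double enolate alkylation of an active methylene compound).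

Step 3
Reactants: 6 6-[6-methyl-3-(3-methylbut-2-en-1-yl)-2-oxohept-5-en-3-yl]-2,2,5-trimethyl-4H-1,3-dioxin-4-one; 7 benzoyl chloride
Product: 8 6-[7-methyl-4-(3-methylbut-2-en-1-yl)-1,3-dioxo-1-phenyloct-6-en-4-yl]-2,2,5-trimethyl-4H-1,3-dioxin-4-one
Conditions: MgBr2·OEt2 (2.5 equiv), i-Pr2NEt (3 equiv), 7 (1.2 equiv), CH2Cl2, 0 °C → rt; 1 M HCl work-up
Reagents that add atoms: none
Why: Only the acetyl CH3 can enolise, and soft enolisation with MgBr2·OEt2 and i-Pr2NEt should give a magnesium enolate that is benzoylated at carbon to a chelated 1,3-diketonate, which resists a second acylation (crossed Claisen-type C-acylation of a ketone under soft enolisation).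

Step 4
Reactants: 8 6-[7-methyl-4-(3-methylbut-2-en-1-yl)-1,3-dioxo-1-phenyloct-6-en-4-yl]-2,2,5-trimethyl-4H-1,3-dioxin-4-one
Product: 10 2-benzoyl-3,5-dihydroxy-6-methyl-4,4-bis(3-methylbut-2-en-1-yl)cyclohexa-2,5-dien-1-one, via acylketene 9 (not isolated)
Conditions: PhMe (0.01 M), Et3N (1.5 equiv), DMAP (0.1 equiv), 110 °C; 1 M HCl work-up
Reagents that add atoms: none
Why: Proposed new method: at 110 °C the dioxinone should undergo retro-[4+2] loss of acetone to acylketene 9, and the carbon between the two carbonyls of the enolised 1-phenyl-1,3-diketone should add to the ketene carbonyl carbon in an intramolecular ene-type C-acylation (enol O–H delivered to the ketene oxygen), after which tautomerisation gives the chelated enol 10. The closest known reactions are dioxinone thermolysis with intramolecular capture of the acylketene by hydroxyl or amine groups, the C-acylation of enol ethers by acylketenes in Effenberger-type cyclisations, and the alkoxide-mediated Claisen cyclisation of 3,5,7-triketo esters to acylphloroglucinols; capture of a dioxinone-derived acylketene by a tethered 1,3-diketone carbon to close a carbocycle is the new element. The six-membered carbocycle closes by 6-exo-dig attack on the ketene C=O (the enolendo and enolexo geometries are both allowed for six-membered rings), assisted by the gem-diprenyl (Thorpe–Ingold) effect. No stereocentre is formed, because the quaternary carbon carries two identical prenyl groups and every other ring carbon is sp2. The selectivity needed is C- over O-acylation and carbocycle over pyranone formation: the quaternary carbon cannot enolise, which removes the conjugated dienol needed for oxa-6π closure to a pyranone, and the diketone carbon is the only carbon nucleophile in the molecule. Any O-acylated isomer would be an activated enol ester that Et3N and DMAP should reopen (acylpyridinium formation or E1cB return to 9), so material is expected to drain into the stabilised β-triketone.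

Compound list
1 | 2,2,5,6-tetramethyl-4H-1,3-dioxin-4-one | CC1=C(C)C(=O)OC(C)(C)O1 | starting material
2 | acetyl chloride | CC(=O)Cl | starting material
3 | 2,2,5-trimethyl-6-(2-oxopropyl)-4H-1,3-dioxin-4-one | CC(=O)CC1=C(C)C(=O)OC(C)(C)O1 | intermediate
4 | 1-bromo-3-methylbut-2-ene (prenyl bromide) | CC(C)=CCBr | starting material
5 | 6-(6-methyl-2-oxohept-5-en-3-yl)-2,2,5-trimethyl-4H-1,3-dioxin-4-one (racemic, not isolated) | CC(=O)C(CC=C(C)C)C1=C(C)C(=O)OC(C)(C)O1 | intermediate
6 | 6-[6-methyl-3-(3-methylbut-2-en-1-yl)-2-oxohept-5-en-3-yl]-2,2,5-trimethyl-4H-1,3-dioxin-4-one | CC(=O)C(CC=C(C)C)(CC=C(C)C)C1=C(C)C(=O)OC(C)(C)O1 | intermediate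
7 | benzoyl chloride | O=C(Cl)c1ccccc1 | starting material
8 | 6-[7-methyl-4-(3-methylbut-2-en-1-yl)-1,3-dioxo-1-phenyloct-6-en-4-yl]-2,2,5-trimethyl-4H-1,3-dioxin-4-one | O=C(CC(=O)C(CC=C(C)C)(CC=C(C)C)C1=C(C)C(=O)OC(C)(C)O1)c1ccccc1 | intermediate
9 | 2-methyl-4,4-bis(3-methylbut-2-en-1-yl)-7-phenylhept-1-ene-1,3,5,7-tetrone (acylketene, not isolated) | CC(=C=O)C(=O)C(CC=C(C)C)(CC=C(C)C)C(=O)CC(=O)c1ccccc1 | intermediate
10 | 2-benzoyl-3,5-dihydroxy-6-methyl-4,4-bis(3-methylbut-2-en-1-yl)cyclohexa-2,5-dien-1-one | CC(C)=CCC1(CC=C(C)C)C(O)=C(C)C(=O)C(C(=O)c2ccccc2)=C1O | target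

Total step count: 4
Longest linear sequence: 4 steps (1 → 3 → 6 → 8 → 10)

Steps most likely to fail

1. Step 4 (carries the label). What may go wrong: capture of the ketene at the enol oxygen instead of carbon with only slow return, or oligomerisation of the ketene before ring closure. The fallback uses known chemistry and sets out from 8. Heating 8 in PhMe/MeOH (110 °C, sealed tube) should intercept the acylketene with methanol, the established conversion of a dioxinone into a β-keto ester, and give methyl 2-methyl-4,4-bis(3-methylbut-2-en-1-yl)-3,5,7-trioxo-7-phenylheptanoate F1 (racemic at C2). NaOMe in MeOH at reflux should then bring about the classical Claisen (Dieckmann) cyclisation of this triketo ester. The diketonate carbon displaces methoxide, the product is held as its stabilised enolate, and acidification returns to the route at 10.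

2. Step 2. What may go wrong: O-alkylation or SN2′ attack in the second, sterically demanding alkylation, or a stall after the first prenylation. The fallback sets out from 3 and is a Tsuji–Trost prenylation with methyl 3-methylbut-2-en-1-yl carbonate (2.5 equiv) and Pd(PPh3)4 (zerovalent palladium) in THF at 50 °C. The soft stabilised carbanion should attack the π-prenyl palladium complex through carbon, at the unsubstituted terminus, under neutral conditions. It comes back to the route directly at 6 and makes no new compound (F0).

3. Step 3. What may go wrong: O-benzoylation, a second acylation, or premature attack of the enolate on the dioxinone carbonyl. The fallback sets out from 6. The kinetic lithium enolate (LiN(SiMe3)2, THF, −78 °C) and benzaldehyde should give the aldol adduct 6-[1-hydroxy-7-methyl-4-(3-methylbut-2-en-1-yl)-3-oxo-1-phenyloct-6-en-4-yl]-2,2,5-trimethyl-4H-1,3-dioxin-4-one F2 (racemic). Oxidation of this β-hydroxy ketone with Dess–Martin periodinane (CH2Cl2, rt) comes back to the route at 8.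

Further compounds
F1 | step 4 | methyl 2-methyl-4,4-bis(3-methylbut-2-en-1-yl)-3,5,7-trioxo-7-phenylheptanoate | COC(=O)C(C)C(=O)C(CC=C(C)C)(CC=C(C)C)C(=O)CC(=O)c1ccccc1
F0 | step 2 | none | none
F2 | step 3 | 6-[1-hydroxy-7-methyl-4-(3-methylbut-2-en-1-yl)-3-oxo-1-phenyloct-6-en-4-yl]-2,2,5-trimethyl-4H-1,3-dioxin-4-one | OC(CC(=O)C(CC=C(C)C)(CC=C(C)C)C1=C(C)C(=O)OC(C)(C)O1)c1ccccc1
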